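**Retrosynthetic overview**
1. The last disconnection is the C2–C1' bond between ring C (pyranone) and ring B. It is opened as a twofold C–H (dehydrogenative) coupling of 3,7,8-trimethoxychromone (C2–H) with unprotected 3,4-dimethoxyphenol (C6–H), with no halide, no metal and no separate protecting-group step.
2. The enabling feature is the vinylogous ester O1–C2=C3–C4=O of ring C. Silylation of the C4 oxygen turns ring C into an aromatic benzopyrylium ion in which C3 (OMe) and C4 (OSi) are blocked, so C2 is the only free electrophilic carbon. C1' of ring B lies ortho to the 2'-oxygen and para to the 4'-methoxy group, which makes it the most nucleophilic CH of the phenol.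
3. The adduct sits one oxidation level low, as a 2H-chromene silyl enol ether. DDQ in the same flask restores the chromone and both silyl groups fall off on work-up, so the one free OH among five OMe groups is bought, not differentiated.
4. Ring C of the chromone is closed by inserting C2 (DMF dimethyl acetal) between the phenol oxygen and the α-CH2 of a 2-hydroxy-ω-methoxyacetophenone. That ketone comes from ortho-lithiation/Weinreb acylation of 1,2,3-trimethoxybenzene and chelation-controlled cleavage of the ortho methyl ether.
5. Ring order: A is bought, C is closed in step 3, and B (bought) is attached in step 4.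

Key step: step 4

Assumption: the target has no stereocentre, and its C2–C1' axis (one ortho OH facing O1 and 3-OMe) rotates freely. It is therefore a single achiral compound, and no step needs stereocontrol.

Step 1
Reactants: 1 1,2,3-trimethoxybenzene; 2 N,2-dimethoxy-N-methylacetamide
Product: 4 2-methoxy-1-(2,3,4-trimethoxyphenyl)ethan-1-one, via 2,3,4-trimethoxyphenyllithium 3 (not isolated)
Conditions: n-BuLi, TMEDA, THF, 0 °C to rt; then 2, −78 to 0 °C; 1 M HCl quench
Reagents that add atoms: none
Why: Directed ortho-metalation next to a terminal methoxy group (the two open ortho sites are equivalent) is followed by a Weinreb ketone synthesis, which stops the addition at the ketone stage; no stereocentre is formed.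

Step 2
Reactants: 4 2-methoxy-1-(2,3,4-trimethoxyphenyl)ethan-1-one
Product: 6 1-(2-hydroxy-3,4-dimethoxyphenyl)-2-methoxyethan-1-one, via aryloxydichloroborane chelate 5 (not isolated)
Conditions: BCl3 (1.1 equiv), CH2Cl2, −78 to 0 °C; then H2O
Reagents that add atoms: none
Why: In this chelation-controlled Lewis-acid ether cleavage, boron bridges the ketone oxygen and the ortho methoxy oxygen in a six-membered chelate, so chloride removes only that aryl methyl group, while the unchelated 3- and 4-methoxy groups and the poorer-leaving aliphatic α-methoxy group should stay.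

Step 3
Reactants: 6 1-(2-hydroxy-3,4-dimethoxyphenyl)-2-methoxyethan-1-one
Product: 8 3,7,8-trimethoxy-4H-chromen-4-one, via enaminone 7 (not isolated)
Conditions: Me2NCH(OMe)2 (3 equiv), toluene, 100 °C; then AcOH, 60 °C
Reagents that add atoms: N,N-dimethylformamide dimethyl acetal, COC(OC)N(C)C
Why: In this enaminone route to chromones, the acetal condenses at the activated α-CH2 to give 7, whose phenol oxygen adds to the β-carbon (6-endo-trig oxa-Michael addition) and expels dimethylamine, which closes ring C; no stereocentre is formed.

Step 4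
Reactants: 8 3,7,8-trimethoxy-4H-chromen-4-one; 9 3,4-dimethoxyphenol
Product: 14 2-(2-hydroxy-4,5-dimethoxyphenyl)-3,7,8-trimethoxy-4H-chromen-4-one, via aryl trimethylsilyl ether 10 (not isolated), via 4-silyloxybenzopyrylium triflate 11 (not isolated), via 2H-chromene silyl enol ether 12 (not isolated), via O-silylated flavone 13 (not isolated)
Conditions: TMSOTf (2.4 equiv), 2,6-lutidine (2.6 equiv), CH2Cl2, 0 to 40 °C; then DDQ (1.0 equiv), −20 to 0 °C; then 1 M HCl, THF, rt
Reagents that add atoms: none
Why: Proposed new method: TMSOTf silylates the phenol to 10 and the C4 oxygen of 8 to the aromatic benzopyrylium ion 11, C6 of 10 attacks C2 of 11 in a Friedel–Crafts step and lutidine takes the arenium proton to leave the 2H-chromene silyl enol ether 12, DDQ then removes the C2 hydride (allylic, benzylic and α to O1) with loss of the O4 silyl group to give 13, and dilute acid frees the 2'-OH. The closest known reaction types are the silyl-triflate-promoted C2 addition of π-nucleophiles (enol silanes, allyl metals, copper acetylides) to chromones through 4-silyloxybenzopyrylium triflates, the capture of flavylium ions by phenols, and the DDQ dehydrogenation of silyl enol ethers and 2H-chromenes; new is their union into a C–H/C–H arylation of a chromone by a phenol. No ring is closed, and the only new stereocentre, C2 of 12, forms as a racemate and is erased by the oxidation, so nothing has to control it. Site selectivity on the cation is secured by the substituents of ring C, since C4 bears the silyloxy donor and C3 the methoxy group and only C2 is free, and an O-bound adduct is an acetal that re-ionises under TMSOTf and so drains to the C-bound product. Site selectivity on ring B is secured by the oxygen pattern, since C6 is ortho to the silyloxy and para to the 3-methoxy group, C2 is flanked on both sides and C5 is activated by one oxygen only. Chemoselectivity of the oxidation rests on 12 being an enediol diether far more electron-rich than 13 or 10, and the lutidine buffer keeps DDQ from acting as an acid-activated arene oxidant.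

**Compound list**
1 | 1,2,3-trimethoxybenzene | COc1cccc(OC)c1OC | starting material
2 | N,2-dimethoxy-N-methylacetamide | COCC(=O)N(C)OC | starting material
3 | 2,3,4-trimethoxyphenyllithium | [Li]c1ccc(OC)c(OC)c1OC | intermediate
4 | 2-methoxy-1-(2,3,4-trimethoxyphenyl)ethan-1-one | COCC(=O)c1ccc(OC)c(OC)c1OC | intermediate
5 | dichloro[6-(methoxyacetyl)-2,3-dimethoxyphenoxy]borane (carbonyl-chelated) | COCC(=O)c1ccc(OC)c(OC)c1OB(Cl)Cl | intermediate
6 | 1-(2-hydroxy-3,4-dimethoxyphenyl)-2-methoxyethan-1-one | COCC(=O)c1ccc(OC)c(OC)c1O | intermediate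
7 | (Z)-3-(dimethylamino)-1-(2-hydroxy-3,4-dimethoxyphenyl)-2-methoxyprop-2-en-1-one (geometry lost on ring closure) | CO/C(=C\N(C)C)C(=O)c1ccc(OC)c(OC)c1O | intermediate
8 | 3,7,8-trimethoxy-4H-chromen-4-one | COc1ccc2c(=O)c(OC)coc2c1OC | intermediate
9 | 3,4-dimethoxyphenol | COc1ccc(O)cc1OC | starting material
10 | (3,4-dimethoxyphenoxy)trimethylsilane | COc1ccc(O[Si](C)(C)C)cc1OC | intermediate
11 | 3,7,8-trimethoxy-4-[(trimethylsilyl)oxy]-1-benzopyrylium trifluoromethanesulfonate | COc1ccc2c(O[Si](C)(C)C)c(OC)c[o+]c2c1OC.[O-]S(=O)(=O)C(F)(F)F | intermediate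
12 | rac-2-{4,5-dimethoxy-2-[(trimethylsilyl)oxy]phenyl}-3,7,8-trimethoxy-4-[(trimethylsilyl)oxy]-2H-chromene | COC1=C(O[Si](C)(C)C)c2ccc(OC)c(OC)c2OC1c1cc(OC)c(OC)cc1O[Si](C)(C)C | intermediate
13 | 2-{4,5-dimethoxy-2-[(trimethylsilyl)oxy]phenyl}-3,7,8-trimethoxy-4H-chromen-4-one | COc1cc(O[Si](C)(C)C)c(-c2oc3c(OC)c(OC)ccc3c(=O)c2OC)cc1OC | intermediate
14 | 2-(2-hydroxy-4,5-dimethoxyphenyl)-3,7,8-trimethoxy-4H-chromen-4-one (achiral) | COc1cc(O)c(-c2oc3c(OC)c(OC)ccc3c(=O)c2OC)cc1OC | target

**Total step count:** 4. **Longest linear sequence:** 4 steps (1 → 4 → 6 → 8 → 14).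

**Steps most likely to fail**

1. Step 4 (bears the label "Proposed new method:").
   - Risk: C–C bond formation may be too slow or reversible, because the cation is stabilised by the 4-silyloxy and 7-methoxy donors. The nucleophile may rest at the O-bound stage, and the dehydrogenation may over-oxidise the electron-rich ring B.
   - Fallback: known chemistry that sets out from 8 and 9 and comes back at 14. Compound 8 is zincated at C2 with TMPZnCl·LiCl (THF, 25 °C) to chloro(3,7,8-trimethoxy-4-oxo-4H-chromen-2-yl)zinc F1. In parallel, 9 is iodinated at C6 (NIS, MeCN, 0 °C) to 2-iodo-4,5-dimethoxyphenol F2 and benzylated (BnBr, K2CO3, DMF) to 1-(benzyloxy)-2-iodo-4,5-dimethoxybenzene F3. Negishi coupling of the two partners (Pd(dba)2, SPhos, THF, 50 °C) should give 2-[2-(benzyloxy)-4,5-dimethoxyphenyl]-3,7,8-trimethoxy-4H-chromen-4-one F4, and hydrogenolysis (H2, Pd/C, EtOAc) should give 14.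

2. Step 2.
   - Risk: the ether cleavage may lose its site selectivity. Boron may attack the α-methoxy group through the competing five-membered chelate, or a second cleavage may occur at the neighbouring 3-methoxy group once the boron aryloxide has formed.
   - Fallback: a route that sets out from 2 and comes back at 6 without any methyl ether cleavage. Commercial 2,3-dimethoxyphenol is protected (MOMCl, i-Pr2NEt, CH2Cl2) as 1,2-dimethoxy-3-(methoxymethoxy)benzene F5. This is lithiated ortho to the acetal oxygen (n-BuLi, THF, 0 °C) to [3,4-dimethoxy-2-(methoxymethoxy)phenyl]lithium F6 and acylated with 2 to 1-[3,4-dimethoxy-2-(methoxymethoxy)phenyl]-2-methoxyethan-1-one F7. HCl in MeOH then removes the acetal and should give 6.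

3. Step 3.
   - Risk: condensation at the oxygen-substituted, less acidic CH2 may be sluggish, and the hot acetal may O-methylate the phenol.
   - Fallback: a route that sets out from 6 and comes back at 8 and brings in C2 at the carboxylate level. Compound 6 is treated with ethyl chlorooxoacetate in pyridine (O-acylation, intramolecular Claisen-type condensation, dehydration) to give ethyl 3,7,8-trimethoxy-4-oxo-4H-chromene-2-carboxylate F8. Acid hydrolysis (aq. HCl, AcOH, reflux) gives 3,7,8-trimethoxy-4-oxo-4H-chromene-2-carboxylic acid F9, and thermal protodecarboxylation (Cu powder, quinoline, heat) should give 8.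

**Further compounds**
F1 | step 4 | chloro(3,7,8-trimethoxy-4-oxo-4H-chromen-2-yl)zinc | COc1ccc2c(=O)c(OC)c([Zn]Cl)oc2c1OC
F2 | step 4 | 2-iodo-4,5-dimethoxyphenol | COc1cc(O)c(I)cc1OC
F3 | step 4 | 1-(benzyloxy)-2-iodo-4,5-dimethoxybenzene | COc1cc(OCc2ccccc2)c(I)cc1OC
F4 | step 4 | 2-[2-(benzyloxy)-4,5-dimethoxyphenyl]-3,7,8-trimethoxy-4H-chromen-4-one | COc1cc(OCc2ccccc2)c(-c2oc3c(OC)c(OC)ccc3c(=O)c2OC)cc1OC
F5 | step 2 | 1,2-dimethoxy-3-(methoxymethoxy)benzene | COCOc1cccc(OC)c1OC
F6 | step 2 | [3,4-dimethoxy-2-(methoxymethoxy)phenyl]lithium | COCOc1c([Li])ccc(OC)c1OC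
F7 | step 2 | 1-[3,4-dimethoxy-2-(methoxymethoxy)phenyl]-2-methoxyethan-1-one | COCOc1c(C(=O)COC)ccc(OC)c1OC
F8 | step 3 | ethyl 3,7,8-trimethoxy-4-oxo-4H-chromene-2-carboxylate | CCOC(=O)c1oc2c(OC)c(OC)ccc2c(=O)c1OC
F9 | step 3 | 3,7,8-trimethoxy-4-oxo-4H-chromene-2-carboxylic acid | OC(=O)c1oc2c(OC)c(OC)ccc2c(=O)c1OC
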